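**Retrosynthetic overview**

1. Feature: the 1,5-related methyl-bearing carbons C4' and C8' of the side chain, each flanked only by CH2 groups, are the saturated counterparts of E-trisubstituted alkenes C3'=C4' and C7'=C8'. The chroman (benzene ring fused to the dihydropyran ring, quaternary C2) is a spectator.
2. C11'–C12' is cut last: a C11' tosylate plus isopropenylmagnesium bromide under copper catalysis, the Grignard reagent also freeing the C6 phenol from its acetate. The 1,1-disubstituted alkene therefore never meets the hydrogenation catalyst.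
3. Key disconnection: the C–H bonds at C3'/C4' and C7'/C8', made together by iridium-catalysed asymmetric hydrogenation of the E,E-dienyl chromanyl acetate carrying a C11' silyl ether.
4. The diene is cut at C2'–C3' (B-alkyl Suzuki coupling of a 2-vinylchroman) and at C5'–C6' (Negishi coupling); both alkene geometries come from syn-methylalumination of terminal alkynes.
5. Ring order: no ring is formed; the chroman bicycle with C2 is taken intact from (S)-Trolox.

Key step: step 11

Remark on numbering: tocopherol numbering is used (chroman C2; side chain C1'–C13', alkene C12'=C13'). C8' has the spatial arrangement of natural α-tocopherol throughout but reads S by the CIP rules once C11' is oxygenated or C12' is sp2, because the C9' branch then outranks the C7' branch.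

Remark on the diene: it is assembled by carbometalation and cross-coupling rather than by allylic sulfone alkylation and reductive desulfonylation. Sulfonyl carbanions and hydride donors attack the aryl acetate, and desulfonylation can move or isomerise the very alkene whose geometry the hydrogenation copies into C4'/C8'.

Assumption: in step 11 the ligand enantiomer is the one that converts E-configured CH2–CH=C(CH3)–CH2 units into the natural-type centres. Its sign is fixed in a trial run against the natural-type series, since the catalyst and not the substrate decides the face.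

Assumption: (S)-Trolox, pent-4-yn-1-ol, (4-bromobut-1-yn-1-yl)trimethylsilane and isopropenylmagnesium bromide solution are bought.

**Route**

Step 1
Reactants: 1 (S)-Trolox [(2S)-6-hydroxy-2,5,7,8-tetramethylchroman-2-carboxylic acid]
Product: 3 (2S)-6-acetoxy-2,5,7,8-tetramethylchroman-2-carboxylic acid, via mixed acetic anhydride 2 (not isolated)
Conditions: Ac2O (3 equiv), pyridine, DMAP (cat.), CH2Cl2, 0 °C → rt; then H2O/THF, rt; aq. HCl work-up
Reagents that add atoms: acetic anhydride, CC(=O)OC(C)=O
Why: DMAP-catalysed O-acylation of the hindered phenol is routine, the carboxyl group that is acetylated at the same time to mixed anhydride 2 is regenerated by water because an acyclic anhydride hydrolyses far faster than the di-ortho-substituted aryl acetate, and the C2 stereocentre is not touched.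

Step 2
Reactants: 3 (2S)-6-acetoxy-2,5,7,8-tetramethylchroman-2-carboxylic acid
Product: 4 [(2S)-2-(hydroxymethyl)-2,5,7,8-tetramethylchroman-6-yl] acetate
Conditions: BH3·SMe2 (1.5 equiv), THF, 0 °C → rt; MeOH quench
Reagents that add atoms: none
Why: Chemoselective borane reduction, in which the carboxylic acid is reduced through its acyloxyborane much faster than an ester, so the aryl acetate should survive and C2 (no α-hydrogen) keeps its configuration.

Step 3
Reactants: 4 [(2S)-2-(hydroxymethyl)-2,5,7,8-tetramethylchroman-6-yl] acetate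
Product: 5 [(2S)-2-formyl-2,5,7,8-tetramethylchroman-6-yl] acetate
Conditions: Dess–Martin periodinane (1.2 equiv), CH2Cl2, rt
Reagents that add atoms: none
Why: Dess–Martin oxidation turns the neopentyl-type primary alcohol into the aldehyde under neutral conditions that leave the acetate alone, and the quaternary α-carbon excludes enolisation or epimerisation.

Step 4
Reactants: 5 [(2S)-2-formyl-2,5,7,8-tetramethylchroman-6-yl] acetate
Product: 6 [(2S)-2-ethenyl-2,5,7,8-tetramethylchroman-6-yl] acetate
Conditions: Ph3PCH3Br (1.15 equiv), KN(SiMe3)2 (1.1 equiv), THF, 0 °C; then 5, −78 °C → 0 °C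
Reagents that add atoms: methyltriphenylphosphonium bromide, C[P+](c1ccccc1)(c1ccccc1)c1ccccc1.[Br-]
Why: Wittig methylenation, in which the non-stabilised ylide adds to the non-enolisable aldehyde at low temperature much faster than it can acylate on the hindered aryl acetate, so C2 is carried through unchanged.

Step 5
Reactants: 7 pent-4-yn-1-ol
Product: 9 (E)-5-iodo-4-methylpent-4-en-1-ol, via alkenylalane 8 (not isolated)
Conditions: AlMe3 (3 equiv), Cp2ZrCl2 (0.25 equiv), CH2Cl2, 0 °C → rt; then I2 (1.2 equiv), THF, −30 → 0 °C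
Reagents that add atoms: trimethylaluminium, C[Al](C)C; iodine, II
Why: Zirconium-catalysed carboalumination adds CH3 and Al syn across the terminal alkyne with CH3 on the internal carbon (the hydroxyl being masked as its aluminium alkoxide), and iodinolysis of the C–Al bond with retention should give the E-iodoalkene that fixes the C7'=C8' geometry.

Step 6
Reactants: 9 (E)-5-iodo-4-methylpent-4-en-1-ol
Product: 10 (E)-tert-butyl[(5-iodo-4-methylpent-4-en-1-yl)oxy]dimethylsilane
Conditions: TBSCl (1.2 equiv), imidazole (2 equiv), DMF, rt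
Reagents that add atoms: tert-butyldimethylsilyl chloride, CC(C)(C)[Si](C)(C)Cl
Why: Standard imidazole-mediated silylation of a primary alcohol, giving the C11' oxygen a group that tolerates organoaluminium, organozinc and hydrogenation conditions.

Step 7
Reactants: 10 (E)-tert-butyl[(5-iodo-4-methylpent-4-en-1-yl)oxy]dimethylsilane; 11 (4-bromobut-1-yn-1-yl)trimethylsilane
Product: 13 (E)-tert-butyldimethyl{[4-methyl-9-(trimethylsilyl)non-4-en-8-yn-1-yl]oxy}silane, via butynylzinc bromide 12 (not isolated)
Conditions: 11 (1.3 equiv), Zn dust (2 equiv), I2 (5 mol%), DMA, 70 °C; then 10, PdCl2(dppf) (3 mol%), THF, rt → 40 °C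
Reagents that add atoms: none
Why: Direct zinc insertion into the primary bromide gives a non-basic alkylzinc halide, and the Negishi sp3–sp2 coupling (oxidative addition of the iodoalkene to zerovalent palladium formed from the divalent precatalyst, transmetalation, reductive elimination) forms C5'–C6' with retention of the E geometry, the wide-bite-angle dppf disfavouring β-hydride elimination.

Step 8
Reactants: 13 (E)-tert-butyldimethyl{[4-methyl-9-(trimethylsilyl)non-4-en-8-yn-1-yl]oxy}silane
Product: 14 (E)-tert-butyldimethyl[(4-methylnon-4-en-8-yn-1-yl)oxy]silane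
Conditions: K2CO3 (0.3 equiv), MeOH, rt
Reagents that add atoms: none
Why: Methoxide-catalysed protodesilylation cleaves only the alkynyl C–Si bond, a primary tert-butyldimethylsilyl ether being stable to K2CO3 in methanol.

Step 9
Reactants: 14 (E)-tert-butyldimethyl[(4-methylnon-4-en-8-yn-1-yl)oxy]silane
Product: 16 (4E,8E)-tert-butyl[(9-iodo-4,8-dimethylnona-4,8-dien-1-yl)oxy]dimethylsilane, via dienylalane 15 (not isolated)
Conditions: AlMe3 (2.5 equiv), Cp2ZrCl2 (0.25 equiv), CH2Cl2, 0 °C → rt; then I2 (1.3 equiv), THF, −30 → 0 °C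
Reagents that add atoms: trimethylaluminium, C[Al](C)C; iodine, II
Why: A second zirconium-catalysed syn-methylalumination of the terminal alkyne followed by iodinolysis with retention should fix the C3'=C4' geometry as E, the existing trisubstituted alkene and the silyl ether being inert to the methylzirconium species.

Step 10
Reactants: 6 [(2S)-2-ethenyl-2,5,7,8-tetramethylchroman-6-yl] acetate; 16 (4E,8E)-tert-butyl[(9-iodo-4,8-dimethylnona-4,8-dien-1-yl)oxy]dimethylsilane
Product: 18 [(2R)-2-[(3E,7E)-11-(tert-butyldimethylsilyloxy)-4,8-dimethylundeca-3,7-dien-1-yl]-2,5,7,8-tetramethylchroman-6-yl] acetate, via B-alkyl-9-BBN 17 (not isolated)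
Conditions: 9-BBN (1.3 equiv), THF, 0 °C → rt; then 16 (1.0 equiv), PdCl2(dppf) (5 mol%), AsPh3 (5 mol%), aq. K3PO4 (3 equiv), DMF, rt
Reagents that add atoms: none
Why: Anti-Markovnikov hydroboration of the monosubstituted alkene by 9-BBN followed by B-alkyl Suzuki–Miyaura coupling with the iodoalkene forms C2'–C3' with retention of the E geometry, the mild phosphate base sparing the hindered aryl acetate and C2 staying a spectator (its descriptor changes to R only through CIP priorities).

Step 11
Reactants: 18 [(2R)-2-[(3E,7E)-11-(tert-butyldimethylsilyloxy)-4,8-dimethylundeca-3,7-dien-1-yl]-2,5,7,8-tetramethylchroman-6-yl] acetate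
Product: 19 [(2R)-2-[(4R,8S)-11-(tert-butyldimethylsilyloxy)-4,8-dimethylundecyl]-2,5,7,8-tetramethylchroman-6-yl] acetate
Conditions: H2 (50 bar), [Ir(cod)(L)][B(C6H3(CF3)2)4] (2 mol%), L = enantiopure 8-[di(o-tolyl)phosphanyloxy]-2-phenyl-5,6,7,8-tetrahydroquinoline, CH2Cl2, rt
Reagents that add atoms: none
Why: Under H2 the cyclooctadiene ligand of the monovalent iridium precatalyst is hydrogenated off and a cationic trivalent iridium dihydride carrying the P,N ligand forms, to which each alkene in turn coordinates, inserts into an Ir–H bond and is released by C–H reductive elimination (a cycle through pentavalent iridium is usually invoked), so only C–H bonds at C3'/C4' and C7'/C8' are made and no ring or skeletal bond is formed. The closest known reaction type is the iridium/P,N-catalysed asymmetric hydrogenation of unfunctionalised, purely alkyl-substituted E-trisubstituted alkenes, as practised on tocotrienyl acetates and farnesol-type chains. C4' and C8' are both set by catalyst control: the ligand pocket distinguishes the enantiofaces through the vinylic hydrogen and the E arrangement of CH3 and CH2R, and since C3'=C4' and C7'=C8' present the same local pattern, one ligand enantiomer should give the same spatial sense at both (4'R and the natural-type arrangement at C8', written 8'S here). The selectivity needed is high face selectivity at two independent alkenes without E/Z or positional isomerisation before reduction; it is secured by the E geometry fixed in steps 5 and 9, by the non-coordinating borate anion in CH2Cl2, and by the remoteness of the acetate, the silyl ether and the C2 stereocentre, which can neither bind the metal nor create a mismatched case. The isopropenyl group, which this catalyst would reduce first, is not yet present.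

Step 12
Reactants: 19 [(2R)-2-[(4R,8S)-11-(tert-butyldimethylsilyloxy)-4,8-dimethylundecyl]-2,5,7,8-tetramethylchroman-6-yl] acetate
Product: 20 [(2R)-2-[(4R,8S)-11-hydroxy-4,8-dimethylundecyl]-2,5,7,8-tetramethylchroman-6-yl] acetate
Conditions: HF·pyridine, pyridine, THF, 0 °C → rt
Reagents that add atoms: none
Why: Fluoride-mediated desilylation under buffered, weakly acidic conditions cleaves the primary silyl ether while leaving the aryl acetate, which basic fluoride sources could remove.

Step 13
Reactants: 20 [(2R)-2-[(4R,8S)-11-hydroxy-4,8-dimethylundecyl]-2,5,7,8-tetramethylchroman-6-yl] acetate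
Product: 21 [(2R)-2-[(4R,8S)-4,8-dimethyl-11-(tosyloxy)undecyl]-2,5,7,8-tetramethylchroman-6-yl] acetate
Conditions: TsCl (1.3 equiv), pyridine, DMAP (cat.), CH2Cl2, 0 °C → rt
Reagents that add atoms: p-toluenesulfonyl chloride, Cc1ccc(cc1)S(Cl)(=O)=O
Why: Sulfonylation of the only free hydroxyl, the phenol being masked as its acetate, activates C11' for substitution.

Step 14
Reactants: 21 [(2R)-2-[(4R,8S)-4,8-dimethyl-11-(tosyloxy)undecyl]-2,5,7,8-tetramethylchroman-6-yl] acetate; 22 isopropenylmagnesium bromide
Product: 24 (2R)-2,5,7,8-tetramethyl-2-[(4R,8S)-4,8,12-trimethyltridec-12-en-1-yl]chroman-6-ol, via bromomagnesium phenoxide tosylate 23 (not isolated)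
Conditions: 22 (6 equiv), THF, 0 °C, 20 min; then Li2CuCl4 (5 mol%), −20 °C → rt; degassed aq. NH4Cl, Ar
Reagents that add atoms: none
Why: The Grignard reagent first cleaves the aryl acetate by acyl substitution (the ketone formed takes up a second equivalent), then the copper-catalysed Kochi-type coupling, in which divalent copper is reduced to a monovalent organocuprate that displaces the primary tosylate, forms C11'–C12' far from the stereocentres and introduces the isopropenyl alkene only after the hydrogenation.

**Compound list**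

1 | (S)-Trolox, (2S)-6-hydroxy-2,5,7,8-tetramethylchroman-2-carboxylic acid | OC(=O)[C@]1(C)CCc2c(C)c(O)c(C)c(C)c2O1 | starting material
2 | (2S)-6-acetoxy-2,5,7,8-tetramethylchroman-2-carboxylic acetic anhydride | CC(=O)OC(=O)[C@]1(C)CCc2c(C)c(OC(C)=O)c(C)c(C)c2O1 | intermediate (not isolated)
3 | (2S)-6-acetoxy-2,5,7,8-tetramethylchroman-2-carboxylic acid | OC(=O)[C@]1(C)CCc2c(C)c(OC(C)=O)c(C)c(C)c2O1 | intermediate
4 | [(2S)-2-(hydroxymethyl)-2,5,7,8-tetramethylchroman-6-yl] acetate | OC[C@]1(C)CCc2c(C)c(OC(C)=O)c(C)c(C)c2O1 | intermediate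
5 | [(2S)-2-formyl-2,5,7,8-tetramethylchroman-6-yl] acetate | O=C[C@]1(C)CCc2c(C)c(OC(C)=O)c(C)c(C)c2O1 | intermediate
6 | [(2S)-2-ethenyl-2,5,7,8-tetramethylchroman-6-yl] acetate | C=C[C@]1(C)CCc2c(C)c(OC(C)=O)c(C)c(C)c2O1 | intermediate
7 | pent-4-yn-1-ol | C#CCCCO | starting material
8 | dimethylaluminium (E)-5-(dimethylalumanyl)-4-methylpent-4-en-1-olate | C[Al](C)OCCC/C(C)=C/[Al](C)C | intermediate (not isolated)
9 | (E)-5-iodo-4-methylpent-4-en-1-ol | OCCC/C(C)=C/I | intermediate
10 | (E)-tert-butyl[(5-iodo-4-methylpent-4-en-1-yl)oxy]dimethylsilane | CC(C)(C)[Si](C)(C)OCCC/C(C)=C/I | intermediate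
11 | (4-bromobut-1-yn-1-yl)trimethylsilane | C[Si](C)(C)C#CCCBr | starting material
12 | [4-(trimethylsilyl)but-3-yn-1-yl]zinc bromide | C[Si](C)(C)C#CCC[Zn]Br | intermediate (not isolated)
13 | (E)-tert-butyldimethyl{[4-methyl-9-(trimethylsilyl)non-4-en-8-yn-1-yl]oxy}silane | CC(C)(C)[Si](C)(C)OCCC/C(C)=C/CCC#C[Si](C)(C)C | intermediate
14 | (E)-tert-butyldimethyl[(4-methylnon-4-en-8-yn-1-yl)oxy]silane | CC(C)(C)[Si](C)(C)OCCC/C(C)=C/CCC#C | intermediate
15 | [(1E,5E)-9-(tert-butyldimethylsilyloxy)-2,6-dimethylnona-1,5-dien-1-yl]dimethylalane | CC(C)(C)[Si](C)(C)OCCC/C(C)=C/CC/C(C)=C/[Al](C)C | intermediate (not isolated)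
16 | (4E,8E)-tert-butyl[(9-iodo-4,8-dimethylnona-4,8-dien-1-yl)oxy]dimethylsilane | CC(C)(C)[Si](C)(C)OCCC/C(C)=C/CC/C(C)=C/I | intermediate
17 | 9-{2-[(2R)-6-acetoxy-2,5,7,8-tetramethylchroman-2-yl]ethyl}-9-borabicyclo[3.3.1]nonane | CC(=O)Oc1c(C)c(C)c2O[C@](C)(CCB3C4CCCC3CCC4)CCc2c1C | intermediate (not isolated)
18 | [(2R)-2-[(3E,7E)-11-(tert-butyldimethylsilyloxy)-4,8-dimethylundeca-3,7-dien-1-yl]-2,5,7,8-tetramethylchroman-6-yl] acetate | CC(C)(C)[Si](C)(C)OCCC/C(C)=C/CC/C(C)=C/CC[C@]1(C)CCc2c(C)c(OC(C)=O)c(C)c(C)c2O1 | intermediate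
19 | [(2R)-2-[(4R,8S)-11-(tert-butyldimethylsilyloxy)-4,8-dimethylundecyl]-2,5,7,8-tetramethylchroman-6-yl] acetate | CC(C)(C)[Si](C)(C)OCCC[C@@H](C)CCC[C@@H](C)CCC[C@]1(C)CCc2c(C)c(OC(C)=O)c(C)c(C)c2O1 | intermediate
20 | [(2R)-2-[(4R,8S)-11-hydroxy-4,8-dimethylundecyl]-2,5,7,8-tetramethylchroman-6-yl] acetate | OCCC[C@@H](C)CCC[C@@H](C)CCC[C@]1(C)CCc2c(C)c(OC(C)=O)c(C)c(C)c2O1 | intermediate
21 | [(2R)-2-[(4R,8S)-4,8-dimethyl-11-(tosyloxy)undecyl]-2,5,7,8-tetramethylchroman-6-yl] acetate | Cc1ccc(cc1)S(=O)(=O)OCCC[C@@H](C)CCC[C@@H](C)CCC[C@]1(C)CCc2c(C)c(OC(C)=O)c(C)c(C)c2O1 | intermediate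
22 | isopropenylmagnesium bromide | C=C(C)[Mg]Br | starting material
23 | bromomagnesium (2R)-2-[(4R,8S)-4,8-dimethyl-11-(tosyloxy)undecyl]-2,5,7,8-tetramethylchroman-6-olate | Cc1ccc(cc1)S(=O)(=O)OCCC[C@@H](C)CCC[C@@H](C)CCC[C@]1(C)CCc2c(C)c(O[Mg]Br)c(C)c(C)c2O1 | intermediate (not isolated)
24 | (2R)-2,5,7,8-tetramethyl-2-[(4R,8S)-4,8,12-trimethyltridec-12-en-1-yl]chroman-6-ol (CNP0115007.1) | C=C(C)CCC[C@@H](C)CCC[C@@H](C)CCC[C@]1(C)CCc2c(C)c(O)c(C)c(C)c2O1 | target

**Step count**

Total: 14 steps. Longest linear sequence: 10 steps (7 → 24 through steps 5–14).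

**Steps most likely to fail**

Step 11. The enantioface discrimination may be incomplete at one of the two alkenes, giving C4' or C8' epimers that ordinary chromatography will not remove. The acidic iridium hydrides may also shift an alkene along the chain before it is reduced, or the catalyst may aggregate into inactive hydride-bridged clusters after the first reduction. Fallback, from 6 back to 20: both methyl-bearing centres are bought instead of made.
- Vinylchroman 6 is hydroborated as in step 10, and borane 17 is oxidised with Me3NO (neutral, so the acetate stays) to [(2S)-2-(2-hydroxyethyl)-2,5,7,8-tetramethylchroman-6-yl] acetate F1. TsCl/pyridine converts this into the tosylate F2.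
- Commercial (R)-citronellyl bromide and Mg give (R)-citronellylmagnesium bromide F3. It is coupled under Li2CuCl4 catalysis with the bromomagnesium alkoxide of commercial (S)-3-bromo-2-methylpropan-1-ol (formed beforehand with EtMgBr) to give (2R,6S)-2,6,10-trimethylundec-9-en-1-ol F4.
- CBr4/PPh3 gives (2R,6S)-1-bromo-2,6,10-trimethylundec-9-ene F5, and Mg gives the corresponding Grignard reagent F6.
- An excess of F6 with F2 and Li2CuCl4 should form C2'–C3' and cleave the acetate, giving the 11'-ene chromanol F7. Ac2O/pyridine gives its acetate F8.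
- Ozonolysis of the C11'=C12' alkene of F8 (O3, CH2Cl2/MeOH, −78 °C, then NaBH4) returns alcohol 20.

Step 14. Substitution of the tosylate by the weakly nucleophilic alkenyl Grignard reagent may be slow, so that exchange of tosylate for bromide, reduction or elimination compete, and the unprotected magnesium chromanoxide may oxidise during the long reaction. Fallback, from 21 back to 24: the polarity of the coupling is inverted.
- NaI in acetone converts 21 into the C11' iodide F12.
- Zn dust with LiCl in THF gives the alkylzinc iodide F13.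
- Negishi coupling of F13 with 2-bromopropene (PdCl2(dppf), THF, rt) gives the acetate of the target F14.
- KOH in MeOH/THF under argon removes the acetate to give 24.

Step 10. Transmetalation from boron may be slow next to the quaternary C2, allowing protodeboronation or homocoupling to take over, and the aqueous base may hydrolyse the acetate during a long reaction. Fallback, from 6 back to 18: a base-free coupling through zinc.
- Hydroboration of 6 and Me3NO oxidation give [(2S)-2-(2-hydroxyethyl)-2,5,7,8-tetramethylchroman-6-yl] acetate F9 (the same compound as F1).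
- I2/PPh3/imidazole gives [(2S)-2-(2-iodoethyl)-2,5,7,8-tetramethylchroman-6-yl] acetate F10.
- Zn dust with LiCl in THF gives the alkylzinc iodide F11.
- Negishi coupling of F11 with iodide 16 (PdCl2(dppf), THF/DMA, 40 °C) gives 18.

**Further compounds**

F1 | step 11 | [(2S)-2-(2-hydroxyethyl)-2,5,7,8-tetramethylchroman-6-yl] acetate | OCC[C@]1(C)CCc2c(C)c(OC(C)=O)c(C)c(C)c2O1
F2 | step 11 | [(2S)-2,5,7,8-tetramethyl-2-(2-tosyloxyethyl)chroman-6-yl] acetate | Cc1ccc(cc1)S(=O)(=O)OCC[C@]1(C)CCc2c(C)c(OC(C)=O)c(C)c(C)c2O1
F3 | step 11 | (R)-citronellylmagnesium bromide | CC(C)=CCC[C@@H](C)CC[Mg]Br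
F4 | step 11 | (2R,6S)-2,6,10-trimethylundec-9-en-1-ol | OC[C@H](C)CCC[C@H](C)CCC=C(C)C
F5 | step 11 | (2R,6S)-1-bromo-2,6,10-trimethylundec-9-ene | BrC[C@H](C)CCC[C@H](C)CCC=C(C)C
F6 | step 11 | [(2R,6S)-2,6,10-trimethylundec-9-en-1-yl]magnesium bromide | Br[Mg]C[C@H](C)CCC[C@H](C)CCC=C(C)C
F7 | step 11 | (2R)-2,5,7,8-tetramethyl-2-[(4R,8S)-4,8,12-trimethyltridec-11-en-1-yl]chroman-6-ol | CC(C)=CCC[C@@H](C)CCC[C@@H](C)CCC[C@]1(C)CCc2c(C)c(O)c(C)c(C)c2O1
F8 | step 11 | [(2R)-2,5,7,8-tetramethyl-2-[(4R,8S)-4,8,12-trimethyltridec-11-en-1-yl]chroman-6-yl] acetate | CC(C)=CCC[C@@H](C)CCC[C@@H](C)CCC[C@]1(C)CCc2c(C)c(OC(C)=O)c(C)c(C)c2O1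
F9 | step 10 | [(2S)-2-(2-hydroxyethyl)-2,5,7,8-tetramethylchroman-6-yl] acetate | OCC[C@]1(C)CCc2c(C)c(OC(C)=O)c(C)c(C)c2O1
F10 | step 10 | [(2S)-2-(2-iodoethyl)-2,5,7,8-tetramethylchroman-6-yl] acetate | ICC[C@]1(C)CCc2c(C)c(OC(C)=O)c(C)c(C)c2O1
F11 | step 10 | {2-[(2S)-6-acetoxy-2,5,7,8-tetramethylchroman-2-yl]ethyl}zinc iodide | I[Zn]CC[C@]1(C)CCc2c(C)c(OC(C)=O)c(C)c(C)c2O1
F12 | step 14 | [(2R)-2-[(4R,8S)-11-iodo-4,8-dimethylundecyl]-2,5,7,8-tetramethylchroman-6-yl] acetate | ICCC[C@@H](C)CCC[C@@H](C)CCC[C@]1(C)CCc2c(C)c(OC(C)=O)c(C)c(C)c2O1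
F13 | step 14 | {(4S,8R)-11-[(2R)-6-acetoxy-2,5,7,8-tetramethylchroman-2-yl]-4,8-dimethylundecyl}zinc iodide | I[Zn]CCC[C@@H](C)CCC[C@@H](C)CCC[C@]1(C)CCc2c(C)c(OC(C)=O)c(C)c(C)c2O1
F14 | step 14 | [(2R)-2,5,7,8-tetramethyl-2-[(4R,8S)-4,8,12-trimethyltridec-12-en-1-yl]chroman-6-yl] acetate | C=C(C)CCC[C@@H](C)CCC[C@@H](C)CCC[C@]1(C)CCc2c(C)c(OC(C)=O)c(C)c(C)c2O1
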